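**Retrosynthetic overview**
1. The target is 4',7-dihydroxy-3,5,6,8-tetramethoxyflavone. Both free phenols travel as benzyl ethers to the last step, O5–Me and O3–Me are late methylations, and the C3 oxygen is placed on a 3-unsubstituted flavone by oxidation of C2=C3.
2. Ring C is cut at C4a–C4, C4–C3 and O1–C2 at once. This gives a 2-iodoresorcinol (ring A), carbon monoxide (C4) and 4-benzyloxyphenylacetylene (C3, C2 and ring B).
3. Feature used: C4a lies between the oxygen-bearing carbons C5 and C8a, and C6 and C8 both carry OMe on either side of C7–O. Ring A therefore has a local mirror plane through C4a and C7, and closure through either hydroxyl of the iodoresorcinol gives the same flavone.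
4. The iodoresorcinol comes from 2,6-dimethoxyphenol by O-benzylation, dibromination para to each OMe, conversion of both bromides through Bpin to OH, and iodination of the last ring C–H.
5. Ring order: rings A and B are bought as benzenes, and ring C is the only ring built (step 6).

Key step: step 6

Remark: dimethyldioxirane is taken as a separately prepared, titrated acetone solution (from acetone and KHSO5), and its preparation is not counted as a step.

**Step 1**
Reactants: 1 2,6-dimethoxyphenol; 2 benzyl bromide
Product: 3 2-(benzyloxy)-1,3-dimethoxybenzene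
Conditions: K2CO3, DMF, rt → 50 °C
Reagents that add atoms: none
Why: Williamson ether synthesis, in which the phenoxide of 1 displaces bromide from 2 by SN2 and the masking removes the strong para-directing power of the free phenol before the bromination.

**Step 2**
Reactants: 3 2-(benzyloxy)-1,3-dimethoxybenzene
Product: 4 3-(benzyloxy)-1,5-dibromo-2,4-dimethoxybenzene
Conditions: NBS (2.1 equiv), MeCN, 0 °C → rt, dark
Reagents that add atoms: N-bromosuccinimide, O=C1CCC(=O)N1Br
Why: Electrophilic aromatic bromination with NBS in a polar solvent, in which each outer methoxy group directs to its own para position while the central benzyloxy group, twisted out of conjugation by its two ortho neighbours, activates the middle C–H only weakly, so the 1,5-dibromide should form.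

**Step 3**
Reactants: 4 3-(benzyloxy)-1,5-dibromo-2,4-dimethoxybenzene
Product: 5 2,2'-[5-(benzyloxy)-4,6-dimethoxy-1,3-phenylene]bis(4,4,5,5-tetramethyl-1,3,2-dioxaborolane)
Conditions: B2pin2 (2.5 equiv), PdCl2(dppf) (5 mol %), KOAc, 1,4-dioxane, 90 °C
Reagents that add atoms: bis(pinacolato)diboron, CC1(C)OB(OC1(C)C)B1OC(C)(C)C(C)(C)O1
Why: Miyaura borylation, in which each C–Br bond has only one ortho substituent and passes through oxidative addition, acetate-assisted transmetalation and reductive elimination, while the weak base KOAc holds back Suzuki coupling.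

**Step 4**
Reactants: 5 the bis(pinacol boronate)
Product: 6 5-(benzyloxy)-4,6-dimethoxybenzene-1,3-diol
Conditions: 30% aq H2O2, NaOH, THF, 0 °C, N2; then dil. HCl
Reagents that add atoms: hydrogen peroxide, OO
Why: Oxidation of arylboronates with basic hydrogen peroxide, in which hydroperoxide adds to boron, the aryl group migrates from B to O at the same ring carbon and the borate ester hydrolyses to the phenol, with low temperature and short contact protecting the electron-rich product.

**Step 5**
Reactants: 6 5-(benzyloxy)-4,6-dimethoxybenzene-1,3-diol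
Product: 7 5-(benzyloxy)-2-iodo-4,6-dimethoxybenzene-1,3-diol
Conditions: I2 (1.05 equiv), NaHCO3, THF–H2O, 0 °C
Reagents that add atoms: iodine, II
Why: Electrophilic aromatic iodination of a resorcinol under hydrogencarbonate buffering, where the single remaining ring C–H lies ortho to both hydroxyls, so no regiochemical choice exists and the mild reagent spares the ring and the benzyl ether.

**Step 6**
Reactants: 7 5-(benzyloxy)-2-iodo-4,6-dimethoxybenzene-1,3-diol; 8 1-(benzyloxy)-4-ethynylbenzene; 9 carbon monoxide
Product: 12 4',7-bis(benzyloxy)-5-hydroxy-6,8-dimethoxyflavone, via aryl ynone 10 (not isolated), via diethylamino enaminone 11 (not isolated)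
Conditions: PdCl2(PPh3)2 (5 mol %), CO (20 bar), Et2NH, 120 °C, autoclave
Reagents that add atoms: none
Why: Zerovalent palladium generated from PdCl2(PPh3)2 in the amine inserts into the C–I bond of 7, CO inserts to give the aroylpalladium iodide, and the acetylide of 8 is transferred and reductively eliminated as ynone 10, which makes C4a–C4 and C4–C3. Et2NH then adds to the β-carbon of 10 to give enaminone 11, and one flanking phenol attacks that carbon and expels the amine, which makes O1–C2. The closest known reaction type is the palladium-catalysed carbonylative Sonogashira coupling–cyclisation of 2-iodophenols with terminal arylacetylenes in a secondary amine, an established flavone synthesis. Ring C closes by a 6-endo-trig addition–elimination and no stereocentre is created. The step needs flavone (6-endo) rather than aurone (5-exo) closure, which 11 secures because its only electrophilic carbon is C2, and it needs CO uptake to outrun direct alkynylation and benzofuran formation, which CO pressure and the absence of any copper salt secure. No choice between the hydroxyls is required, because the mirror plane of 7 through C–I and C–OBn makes both closures converge on 12, the spectator hydroxyl ending as the hydrogen-bonded 5-OH.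

**Step 7**
Reactants: 12 4',7-bis(benzyloxy)-5-hydroxy-6,8-dimethoxyflavone
Product: 13 4',7-bis(benzyloxy)-5,6,8-trimethoxyflavone
Conditions: MeI, K2CO3, DMF, 50 °C
Reagents that add atoms: iodomethane, CI
Why: Williamson O-methylation, in which carbonate in a dipolar aprotic solvent with gentle heating overcomes the 5-OH···O=C4 hydrogen bond and the phenoxide is methylated by SN2, removing the only oxidisable free phenol before step 8.

**Step 8**
Reactants: 13 4',7-bis(benzyloxy)-5,6,8-trimethoxyflavone
Product: 15 4',7-bis(benzyloxy)-3-hydroxy-5,6,8-trimethoxyflavone, via racemic flavone 2,3-epoxide 14 (not isolated)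
Conditions: dimethyldioxirane (acetone solution), CH2Cl2, 0 °C → rt; then p-TsOH·H2O (cat.), CH2Cl2, rt
Reagents that add atoms: dimethyldioxirane, CC1(C)OO1
Why: Dimethyldioxirane epoxidation of the enol-ether-like C2=C3 bond of a flavone followed by acid-catalysed oxirane opening, in which C2–O ionises to the cation stabilised by O1 and ring B and loss of H3 gives the flavonol, so the two transient stereocentres of racemic 14 are erased.

**Step 9**
Reactants: 15 4',7-bis(benzyloxy)-3-hydroxy-5,6,8-trimethoxyflavone
Product: 16 4',7-bis(benzyloxy)-3,5,6,8-tetramethoxyflavone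
Conditions: MeI, K2CO3, acetone, reflux
Reagents that add atoms: iodomethane, CI
Why: Williamson O-methylation of the acidic flavonol 3-OH, the only free hydroxyl in 15.

**Step 10**
Reactants: 16 4',7-bis(benzyloxy)-3,5,6,8-tetramethoxyflavone
Product: 17 4',7-dihydroxy-3,5,6,8-tetramethoxyflavone (target)
Conditions: H2 (1 atm), 10% Pd/C, EtOAc–MeOH, rt
Reagents that add atoms: none
Why: Catalytic hydrogenolysis of benzyl aryl ethers, which cleaves both O–CH2Ph bonds under one atmosphere of hydrogen while the tetrasubstituted vinylogous-ester C2=C3 bond, the C4 carbonyl and the four methyl ethers stay untouched.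

**Compound list**
1 | 2,6-dimethoxyphenol | COc1cccc(OC)c1O | starting material
2 | benzyl bromide | BrCc1ccccc1 | starting material
3 | 2-(benzyloxy)-1,3-dimethoxybenzene | COc1cccc(OC)c1OCc1ccccc1 | intermediate
4 | 3-(benzyloxy)-1,5-dibromo-2,4-dimethoxybenzene | COc1c(Br)cc(Br)c(OC)c1OCc1ccccc1 | intermediate
5 | 2,2'-[5-(benzyloxy)-4,6-dimethoxy-1,3-phenylene]bis(4,4,5,5-tetramethyl-1,3,2-dioxaborolane) | COc1c(B2OC(C)(C)C(C)(C)O2)cc(B2OC(C)(C)C(C)(C)O2)c(OC)c1OCc1ccccc1 | intermediate
6 | 5-(benzyloxy)-4,6-dimethoxybenzene-1,3-diol | COc1c(O)cc(O)c(OC)c1OCc1ccccc1 | intermediate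
7 | 5-(benzyloxy)-2-iodo-4,6-dimethoxybenzene-1,3-diol | COc1c(O)c(I)c(O)c(OC)c1OCc1ccccc1 | intermediate
8 | 1-(benzyloxy)-4-ethynylbenzene | C#Cc1ccc(OCc2ccccc2)cc1 | starting material
9 | carbon monoxide | [C-]#[O+] | starting material
10 | 1-[4-(benzyloxy)-2,6-dihydroxy-3,5-dimethoxyphenyl]-3-[4-(benzyloxy)phenyl]prop-2-yn-1-one (aryl ynone, not isolated) | O=C(C#Cc1ccc(OCc2ccccc2)cc1)c1c(O)c(OC)c(OCc2ccccc2)c(OC)c1O | intermediate
11 | (E)-1-[4-(benzyloxy)-2,6-dihydroxy-3,5-dimethoxyphenyl]-3-[4-(benzyloxy)phenyl]-3-(diethylamino)prop-2-en-1-one (enaminone, not isolated; the push–pull C=C rotates readily) | O=C(/C=C(/N(CC)CC)c1ccc(OCc2ccccc2)cc1)c1c(O)c(OC)c(OCc2ccccc2)c(OC)c1O | intermediate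
12 | 4',7-bis(benzyloxy)-5-hydroxy-6,8-dimethoxyflavone | COc1c(OCc2ccccc2)c(OC)c2oc(-c3ccc(OCc4ccccc4)cc3)cc(=O)c2c1O | intermediate
13 | 4',7-bis(benzyloxy)-5,6,8-trimethoxyflavone | COc1c(OCc2ccccc2)c(OC)c2oc(-c3ccc(OCc4ccccc4)cc3)cc(=O)c2c1OC | intermediate
14 | racemic 4',7-bis(benzyloxy)-2,3-epoxy-5,6,8-trimethoxyflavanone (oxirane cis-fused to ring C, H3 and ring B on the same face; one enantiomer drawn; not isolated) | O=C1[C@@H]2O[C@]2(c3ccc(OCc4ccccc4)cc3)Oc5c1c(OC)c(OC)c(OCc6ccccc6)c5OC | intermediate
15 | 4',7-bis(benzyloxy)-3-hydroxy-5,6,8-trimethoxyflavone | COc1c(OCc2ccccc2)c(OC)c2oc(-c3ccc(OCc4ccccc4)cc3)c(O)c(=O)c2c1OC | intermediate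
16 | 4',7-bis(benzyloxy)-3,5,6,8-tetramethoxyflavone | COc1c(OCc2ccccc2)c(OC)c2oc(-c3ccc(OCc4ccccc4)cc3)c(OC)c(=O)c2c1OC | intermediate
17 | 4',7-dihydroxy-3,5,6,8-tetramethoxyflavone | COc1c(O)c(OC)c2oc(-c3ccc(O)cc3)c(OC)c(=O)c2c1OC | target

Total step count: 10
Longest linear sequence: 10 steps (1 → 17); alkyne 8 and CO 9 enter at step 6.

**Steps most likely to fail**

**Step 6.**
- Risk: oxidative addition into the crowded, very electron-rich C–I bond may be slow. Protodeiodination, capture of the aroylpalladium species by Et2NH, or CO-free alkynylation followed by benzofuran closure could then take over.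
- Fallback: polar acylation replaces the palladium carbonylation. It sets out from 7 and 8 and comes back at 10, and from there at 12.
- Iodide 7 is protected with MOMCl and i-Pr2NEt in CH2Cl2 as 1-(benzyloxy)-4-iodo-2,6-dimethoxy-3,5-bis(methoxymethoxy)benzene F1. Iodine–lithium exchange (n-BuLi, THF, −78 °C) then gives the doubly chelated [4-(benzyloxy)-3,5-dimethoxy-2,6-bis(methoxymethoxy)phenyl]lithium F2.
- Separately, 8 is deprotonated with n-BuLi to lithium [4-(benzyloxy)phenyl]acetylide F3. This is acylated with N-methoxy-N-methylcarbamoyl chloride to 3-[4-(benzyloxy)phenyl]-N-methoxy-N-methylprop-2-ynamide F4.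
- Addition of F2 to F4 (Weinreb ketone synthesis) and a cold dilute HCl quench should give 1-[4-(benzyloxy)-3,5-dimethoxy-2,6-bis(methoxymethoxy)phenyl]-3-[4-(benzyloxy)phenyl]prop-2-yn-1-one F5.
- HCl in MeOH removes both acetals to give 10. Warming 10 in Et2NH carries it through 11 to 12.

**Step 8.**
- Risk: epoxidation of the vinylogous-ester double bond may be slow. The excess oxidant could then attack the benzylic C–H bonds or the electron-rich rings, and the oxirane could open unproductively.
- Fallback: deprotonation at C3 replaces alkene oxidation. It sets out from 13 and comes back at 15.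
- LiN(i-Pr)2 in THF at −78 °C removes H3 next to the C4 carbonyl to give 4',7-bis(benzyloxy)-3-lithio-5,6,8-trimethoxyflavone F6.
- B(OMe)3 traps F6 as dimethyl [4',7-bis(benzyloxy)-5,6,8-trimethoxyflavon-3-yl]boronate F7.
- AcOH followed by aqueous H2O2 converts the C–B bond to C–OH and gives 15.

**Step 3.**
- Risk: the second borylation may stay incomplete, protodebromination may occur, and bromide and freshly formed boronate may oligomerise by Suzuki-type coupling.
- Fallback: direct C–O bond formation replaces C–B formation and oxidation. It sets out from 4 and comes back at 6, bypassing 5 and step 4.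
- The reaction is the palladium-catalysed hydroxylation of both aryl bromides with Pd2(dba)3, t-BuXPhos and KOH in 1,4-dioxane–H2O at 100 °C under N2, followed by acidification. No new compound arises on this path (F0).

**Further compounds**
F1 | step 6 | 1-(benzyloxy)-4-iodo-2,6-dimethoxy-3,5-bis(methoxymethoxy)benzene | COCOc1c(I)c(OCOC)c(OC)c(OCc2ccccc2)c1OC
F2 | step 6 | [4-(benzyloxy)-3,5-dimethoxy-2,6-bis(methoxymethoxy)phenyl]lithium | [Li]c1c(OCOC)c(OC)c(OCc2ccccc2)c(OC)c1OCOC
F3 | step 6 | lithium [4-(benzyloxy)phenyl]acetylide | [Li]C#Cc1ccc(OCc2ccccc2)cc1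
F4 | step 6 | 3-[4-(benzyloxy)phenyl]-N-methoxy-N-methylprop-2-ynamide | CON(C)C(=O)C#Cc1ccc(OCc2ccccc2)cc1
F5 | step 6 | 1-[4-(benzyloxy)-3,5-dimethoxy-2,6-bis(methoxymethoxy)phenyl]-3-[4-(benzyloxy)phenyl]prop-2-yn-1-one | O=C(C#Cc1ccc(OCc2ccccc2)cc1)c1c(OCOC)c(OC)c(OCc2ccccc2)c(OC)c1OCOC
F6 | step 8 | 4',7-bis(benzyloxy)-3-lithio-5,6,8-trimethoxyflavone | COc1c(OCc2ccccc2)c(OC)c2oc(-c3ccc(OCc4ccccc4)cc3)c([Li])c(=O)c2c1OC
F7 | step 8 | dimethyl [4',7-bis(benzyloxy)-5,6,8-trimethoxyflavon-3-yl]boronate | COc1c(OCc2ccccc2)c(OC)c2oc(-c3ccc(OCc4ccccc4)cc3)c(B(OC)OC)c(=O)c2c1OC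
F0 | step 3 | none | none
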